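Numbering follows benzofuran: ring B is O1–C2–C3–C3a–C7a and ring A is C3a–C4–C5–C6–C7–C7a. The enabling feature is that C6 in ring A is a single carbonyl carbon held only by C5 and C7. Without it, the chain C7–C7a–C3a–C4–C5 folds into a vinylcyclopropane (C7=C7a on the ring C3a–C4–C5) that is spiro-fused to ring B at C3a and locked s-cis.
Retrosynthetic cuts, in order: the C4/C7 hydrogens (dehydrogenation); C5–C6 and C6–C7 (loss of CO, which restores C3a–C5); C7a=C7 (lactone methylenation); C3a–C4 and C4–C5 (CH2 transfer); C3a–C5 (acylation); C2–C3 (crotylboration).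
Forward: ring B is made first as a trans γ-lactone and opened for one stage to an allylic alcohol, so that the cyclopropane goes on under hydroxyl direction. Ring B is then re-closed and methylenated, and ring A is closed last by CO insertion.
Stereochemistry: C2 and C3 come from a catalyst-controlled anti crotylboration. C5 comes from syn-specific CH2 transfer to a Z enol ether, on the face chosen by a chiral dioxaborolane, and is carried with retention through the carbonylation. The spiro centre C3a is only a relay and ends sp2.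

Key step: step 11

Assumption: the facial sense of (S)-TRIP and of the (4S,5S)-dioxaborolane is extrapolated from benzaldehyde and cinnamyl alcohol, for which the mirror-image reagents give the 1R carbinol and the (1S,2S)-cyclopropylmethanol; benzofuran numbering is used for the atoms of every intermediate.

Step 1
Reactants: 1 3,4,5-trimethoxybenzaldehyde; 2 (E)-crotylboronic acid pinacol ester
Product: 4 (1S,2S)-2-methyl-1-(3,4,5-trimethoxyphenyl)but-3-en-1-ol, via pinacol borate ester 3 (not isolated)
Conditions: (S)-TRIP (5 mol %), 4 Å MS, toluene, −30 °C; aq. NaHCO3 work-up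
Reagents that add atoms: none
Why: Chiral-phosphoric-acid-catalysed crotylboration passes through a closed chair (Zimmerman–Traxler) transition state, so the E boronate can only give the anti pair that becomes the trans C2/C3 relationship, while the acid, hydrogen-bonded to the boronate oxygen and the formyl hydrogen, exposes the aldehyde face that leads to 1S,2S.

Step 2
Reactants: 4 (1S,2S)-2-methyl-1-(3,4,5-trimethoxyphenyl)but-3-en-1-ol
Product: 6 (1S,2S)-2-methyl-1-(3,4,5-trimethoxyphenyl)butane-1,4-diol, via bis-boryl adduct 5 (not isolated)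
Conditions: 9-BBN (2.5 equiv), THF, 0 °C → rt; then 3 M NaOH, 30% H2O2, 0 °C
Reagents that add atoms: hydrogen peroxide, OO
Why: Brown hydroboration–oxidation with the bulky 9-BBN puts boron on the terminal carbon of the monosubstituted alkene (the free hydroxyl merely consumes one equivalent as a borinate), and oxidation with retention gives the primary alcohol without touching C2 or C3.

Step 3
Reactants: 6 (1S,2S)-2-methyl-1-(3,4,5-trimethoxyphenyl)butane-1,4-diol
Product: 8 (4S,5S)-4-methyl-5-(3,4,5-trimethoxyphenyl)dihydrofuran-2(3H)-one, via lactol 7 (not isolated)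
Conditions: TEMPO (10 mol %), PhI(OAc)2 (2.3 equiv), CH2Cl2, rt
Reagents that add atoms: none
Why: In this oxoammonium-mediated oxidative lactonisation of a 1,4-diol the unhindered primary alcohol is oxidised much faster than the secondary benzylic one, the hydroxy aldehyde closes to lactol 7 and this is oxidised again, so ring B is closed as the trans lactone with both stereocentres intact.

Step 4
Reactants: 9 but-3-enoic acid
Product: 10 but-3-enoyl chloride
Conditions: (COCl)2 (1.1 equiv), DMF (cat.), CH2Cl2, 0 °C → rt; concentrated cold and used at once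
Reagents that add atoms: oxalyl chloride, ClC(=O)C(=O)Cl
Why: Acid chloride formation through the Vilsmeier-type chloroiminium species runs without base, so the β,γ double bond has no path into conjugation.

Step 5
Reactants: 8 (4S,5S)-4-methyl-5-(3,4,5-trimethoxyphenyl)dihydrofuran-2(3H)-one; 10 but-3-enoyl chloride
Product: 13 (4S,5S)-3-(but-3-enoyl)-4-methyl-5-(3,4,5-trimethoxyphenyl)dihydrofuran-2(3H)-one (labile at C3a, partly enolised), via lactone lithium enolate 11 (not isolated), via chelated lithium enolate 12 (not isolated)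
Conditions: LiN(SiMe3)2 (2.1 equiv), THF, −78 °C; 10 (1.05 equiv), −78 °C; AcOH (2.2 equiv), −78 °C
Reagents that add atoms: none
Why: In this crossed Claisen C-acylation of a lactone lithium enolate the acyl carbon ends on C3a whether chloride 10 is attacked directly or first loses HCl to vinylketene, and the second equivalent of base stores the product as the chelated 1,3-dicarbonyl enolate 12, in which the allyl double bond cannot move, until the cold acetic acid quench (the C3a centre is flattened in step 6).

Step 6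
Reactants: 13 (4S,5S)-3-(but-3-enoyl)-4-methyl-5-(3,4,5-trimethoxyphenyl)dihydrofuran-2(3H)-one
Product: 14 (3Z,4S,5S)-3-(1-methoxybut-3-en-1-ylidene)-4-methyl-5-(3,4,5-trimethoxyphenyl)dihydrofuran-2(3H)-one (OMe cis to the lactone carbonyl)
Conditions: Me3SiCHN2 (2 M in hexanes, 1.5 equiv), toluene/MeOH 4:1, 0 °C → rt
Reagents that add atoms: trimethylsilyldiazomethane, C[Si](C)(C)C=[N+]=[N-]
Why: O-Methylation of an enolisable 1,3-dicarbonyl compound with trimethylsilyldiazomethane in methanol starts by proton transfer from the internally hydrogen-bonded enol, whose oxygen lies cis to the lactone carbonyl, and the methyldiazonium ion pair should collapse on that oxygen faster than the C3a–C5 bond rotates, giving the Z enol ether under neutral conditions that leave the skipped diene alone.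

Step 7
Reactants: 14 (3Z,4S,5S)-3-(1-methoxybut-3-en-1-ylidene)-4-methyl-5-(3,4,5-trimethoxyphenyl)dihydrofuran-2(3H)-one
Product: 15 (1S,2S,3Z)-3-(hydroxymethyl)-4-methoxy-2-methyl-1-(3,4,5-trimethoxyphenyl)hepta-3,6-dien-1-ol
Conditions: i-Bu2AlH (4.5 equiv), CH2Cl2, −78 → −20 °C; aq. potassium sodium tartrate; used without chromatography
Reagents that add atoms: none
Why: 1,2-Reduction of a β-alkoxyacrylate-type lactone with i-Bu2AlH keeps the alkene geometry and removes the carbonyl pull, turning a deactivated push–pull alkene into an electron-rich enol ether with its own allylic hydroxyl, which is what makes the next step selective over the allyl group.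

Step 8
Reactants: 15 (1S,2S,3Z)-3-(hydroxymethyl)-4-methoxy-2-methyl-1-(3,4,5-trimethoxyphenyl)hepta-3,6-dien-1-ol
Product: 16 {(1R,2S)-2-allyl-1-[(1S,2S)-1-hydroxy-1-(3,4,5-trimethoxyphenyl)propan-2-yl]-2-methoxycyclopropyl}methanol (OMe cis to CH2OH)
Conditions: Et2Zn (3.5 equiv), CH2I2 (7 equiv), DME (3.5 equiv), (4S,5S)-2-butyl-N,N,N',N'-tetramethyl-1,3,2-dioxaborolane-4,5-dicarboxamide (1.2 equiv), CH2Cl2, −10 → 0 °C; aq. NH4Cl, then aq. NaOH wash
Reagents that add atoms: diiodomethane, ICI
Why: In the Charette asymmetric Simmons–Smith cyclopropanation the allylic zinc alkoxide, bound to the chiral dioxaborolane, delivers CH2 to the neighbouring tetrasubstituted enol ether far faster than free carbenoid reaches the remote monosubstituted alkene, the concerted syn addition turns Z geometry into OMe cis to CH2OH, and the (4S,5S) controller (helped by the C2 zinc alkoxide on the same face) selects the face that makes C5 S and C3a R.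

Step 9
Reactants: 16 {(1R,2S)-2-allyl-1-[(1S,2S)-1-hydroxy-1-(3,4,5-trimethoxyphenyl)propan-2-yl]-2-methoxycyclopropyl}methanol
Product: 18 (1S,3S,6S,7S)-1-allyl-1-methoxy-7-methyl-6-(3,4,5-trimethoxyphenyl)-5-oxaspiro[2.4]heptan-4-one, via spiro lactol 17 (not isolated)
Conditions: TEMPO (20 mol %), PhI(OAc)2 (2.3 equiv), CH2Cl2/aq. pH 7 phosphate buffer, 0 °C → rt
Reagents that add atoms: none
Why: The same TEMPO/PhI(OAc)2 oxidative lactonisation as in step 3, buffered because the transient 2-methoxycyclopropanecarbaldehyde is acid-sensitive, sees the aldehyde trapped at once by the C2 hydroxyl as lactol 17 and re-closes ring B without touching the cyclopropane stereocentres.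

Step 10
Reactants: 18 (1S,3S,6S,7S)-1-allyl-1-methoxy-7-methyl-6-(3,4,5-trimethoxyphenyl)-5-oxaspiro[2.4]heptan-4-one
Product: 19 (1S,3R,6S,7S)-1-allyl-1-methoxy-7-methyl-4-methylidene-6-(3,4,5-trimethoxyphenyl)-5-oxaspiro[2.4]heptane
Conditions: Cp2TiMe2 (2.5 equiv), toluene, 70 °C, dark; filtration through basic alumina
Reagents that add atoms: dimethyltitanocene Cp2TiMe2, C[Ti](C)(C1C=CC=C1)C1C=CC=C1
Why: In the Petasis methylenation, Cp2Ti=CH2 released on heating converts lactones into exocyclic enol ethers under neutral conditions that a donor–acceptor cyclopropane and a terminal alkene tolerate, and because C3a is quaternary the new C7a=C7 bond cannot slip into the ring.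

Step 11
Reactants: 19 (1S,3R,6S,7S)-1-allyl-1-methoxy-7-methyl-4-methylidene-6-(3,4,5-trimethoxyphenyl)-5-oxaspiro[2.4]heptane; 20 carbon monoxide
Product: 21 (2S,3S,5S)-5-allyl-5-methoxy-3-methyl-2-(3,4,5-trimethoxyphenyl)-2,3,4,7-tetrahydro-1-benzofuran-6(5H)-one
Conditions: [Rh(CO)2Cl]2 (5–10 mol %), CO (1 atm), 4 Å MS, toluene, 90 °C
Reagents that add atoms: none
Why: Monovalent rhodium binds the exocyclic C7=C7a bond, adds oxidatively into the adjoining C3a–C5 bond to give a six-membered trivalent rhodacycle (σ bond to C5, π-allyl over C3a–C7a–C7), CO migrates into the Rh–C5 bond, and reductive elimination joins the acyl carbon C6 to C7, leaving C3a=C7a. The closest known reaction type is the rhodium-, cobalt- or iron-carbonyl-mediated [5+1] carbonylation of vinylcyclopropanes to β,γ-cyclohexenones. Ring A is closed by ring expansion, the three-membered ring and one CO becoming a six-membered ring through reductive elimination from the seven-membered acyl rhodacycle. No stereocentre is formed: C5 should keep its S configuration because both the front-side insertion into C3a–C5 and the alkyl migration to CO proceed with retention, C2 and C3 are spectators, and C3a becomes sp2. The step needs cleavage of C3a–C5 and not of the less hindered C3a–C4: ring B holds the alkene s-cis in the plane that bisects the cyclopropane, so the alkene face syn to the C3 methyl lies over C3a–C5 and the face syn to the C2 aryl group lies over C3a–C4, and rhodium should take the first face because the aryl group shields the other and the C5 methoxy group, cis to C7a, can bind the metal there, while this bond is also the most strained and is polarised by the oxygen donor. The CO atmosphere holds back the vinylcyclopropane–cyclopentene shift and β-hydride loss from the tertiary alkyl, and the sieves protect the enol ether.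

Step 12
Reactants: 21 (2S,3S,5S)-5-allyl-5-methoxy-3-methyl-2-(3,4,5-trimethoxyphenyl)-2,3,4,7-tetrahydro-1-benzofuran-6(5H)-one
Product: 22 (2S,3S,5S)-5-allyl-6-(tert-butyldimethylsilyloxy)-5-methoxy-3-methyl-2-(3,4,5-trimethoxyphenyl)-2,3,4,5-tetrahydro-1-benzofuran
Conditions: t-BuMe2SiOTf (1.3 equiv), Et3N (2.5 equiv), CH2Cl2, 0 °C; aq. NaHCO3, short Et3N-deactivated silica plug
Reagents that add atoms: tert-butyldimethylsilyl triflate, CC(C)(C)[Si](C)(C)OS(=O)(=O)C(F)(F)F
Why: In this soft enolisation with a silyl triflate and an amine only C7 can be deprotonated because C5 is quaternary, and both 21 and any conjugated isomer formed from it converge on the same 6-silyloxy C6=C7/C7a=C3a diene.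

Step 13
Reactants: 22 (2S,3S,5S)-5-allyl-6-(tert-butyldimethylsilyloxy)-5-methoxy-3-methyl-2-(3,4,5-trimethoxyphenyl)-2,3,4,5-tetrahydro-1-benzofuran
Product: 23 (2S,3S,5S)-5-allyl-5-methoxy-3-methyl-2-(3,4,5-trimethoxyphenyl)-2,3-dihydro-1-benzofuran-6(5H)-one (CNP0316836.1)
Conditions: DDQ (1.05 equiv), CH2Cl2, −20 → 0 °C; aq. NaHCO3
Reagents that add atoms: none
Why: DDQ dehydrogenation of a silyl dienol ether, the counterpart of the 3,5-dienol ether to 4,6-dien-3-one oxidation of steroids, takes hydride from C4 to give a pentadienyl cation stabilised by O1 and the silyloxy group, loss of silicon leaves the C7=C7a/C3a=C4 dienone, and since the quinone should stack on the face away from the C2 aryl group, where C3 offers only its methyl, the competing C3–H abstraction is disfavoured.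

Compound list
1 | 3,4,5-trimethoxybenzaldehyde | COc1cc(C=O)cc(OC)c1OC | starting material
2 | (E)-crotylboronic acid pinacol ester | C/C=C/CB1OC(C)(C)C(C)(C)O1 | starting material
3 | pinacol borate ester of alcohol 4 | CC1(C)OB(O[C@H](c2cc(OC)c(OC)c(OC)c2)[C@H](C=C)C)OC1(C)C | intermediate
4 | (1S,2S)-2-methyl-1-(3,4,5-trimethoxyphenyl)but-3-en-1-ol | O[C@H](c1cc(OC)c(OC)c(OC)c1)[C@H](C=C)C | intermediate
5 | O,C-bis(9-borabicyclo[3.3.1]nonan-9-yl) adduct of 4 | B1(O[C@H](c2cc(OC)c(OC)c(OC)c2)[C@H](CCB2C3CCCC2CCC3)C)C2CCCC1CCC2 | intermediate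
6 | (1S,2S)-2-methyl-1-(3,4,5-trimethoxyphenyl)butane-1,4-diol | O[C@H](c1cc(OC)c(OC)c(OC)c1)[C@H](CCO)C | intermediate
7 | (4S,5S)-4-methyl-5-(3,4,5-trimethoxyphenyl)tetrahydrofuran-2-ol (anomers) | OC1C[C@H](C)[C@@H](c2cc(OC)c(OC)c(OC)c2)O1 | intermediate
8 | (4S,5S)-4-methyl-5-(3,4,5-trimethoxyphenyl)dihydrofuran-2(3H)-one | O=C1C[C@H](C)[C@@H](c2cc(OC)c(OC)c(OC)c2)O1 | intermediate
9 | but-3-enoic acid | C=CCC(=O)O | starting material
10 | but-3-enoyl chloride | C=CCC(=O)Cl | intermediate
11 | lithium enolate of lactone 8 | [Li+].[O-]C1=C[C@H](C)[C@@H](c2cc(OC)c(OC)c(OC)c2)O1 | intermediate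
12 | chelated lithium enolate of keto lactone 13 (O− cis to the lactone carbonyl) | [Li+].C=CC/C([O-])=C1/C(=O)O[C@H](c2cc(OC)c(OC)c(OC)c2)[C@H]1C | intermediate
13 | (4S,5S)-3-(but-3-enoyl)-4-methyl-5-(3,4,5-trimethoxyphenyl)dihydrofuran-2(3H)-one | C=CCC(=O)C1C(=O)O[C@H](c2cc(OC)c(OC)c(OC)c2)[C@H]1C | intermediate
14 | (3Z,4S,5S)-3-(1-methoxybut-3-en-1-ylidene)-4-methyl-5-(3,4,5-trimethoxyphenyl)dihydrofuran-2(3H)-one | C=CC/C(OC)=C1/C(=O)O[C@H](c2cc(OC)c(OC)c(OC)c2)[C@H]1C | intermediate
15 | (1S,2S,3Z)-3-(hydroxymethyl)-4-methoxy-2-methyl-1-(3,4,5-trimethoxyphenyl)hepta-3,6-dien-1-ol | C=CC/C(OC)=C(/CO)[C@H](C)[C@H](O)c1cc(OC)c(OC)c(OC)c1 | intermediate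
16 | {(1R,2S)-2-allyl-1-[(1S,2S)-1-hydroxy-1-(3,4,5-trimethoxyphenyl)propan-2-yl]-2-methoxycyclopropyl}methanol | C=CC[C@]1(OC)C[C@]1(CO)[C@H](C)[C@H](O)c1cc(OC)c(OC)c(OC)c1 | intermediate
17 | spiro lactol, the 4-hydroxy analogue of 18 (anomers) | C=CC[C@]1(OC)C[C@@]12C(O)O[C@H](c1cc(OC)c(OC)c(OC)c1)[C@H]2C | intermediate
18 | (1S,3S,6S,7S)-1-allyl-1-methoxy-7-methyl-6-(3,4,5-trimethoxyphenyl)-5-oxaspiro[2.4]heptan-4-one | C=CC[C@]1(OC)C[C@@]12C(=O)O[C@H](c1cc(OC)c(OC)c(OC)c1)[C@H]2C | intermediate
19 | (1S,3R,6S,7S)-1-allyl-1-methoxy-7-methyl-4-methylidene-6-(3,4,5-trimethoxyphenyl)-5-oxaspiro[2.4]heptane | C=CC[C@]1(OC)C[C@@]12C(=C)O[C@H](c1cc(OC)c(OC)c(OC)c1)[C@H]2C | intermediate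
20 | carbon monoxide | [C-]#[O+] | starting material
21 | (2S,3S,5S)-5-allyl-5-methoxy-3-methyl-2-(3,4,5-trimethoxyphenyl)-2,3,4,7-tetrahydro-1-benzofuran-6(5H)-one | C=CC[C@]1(OC)CC2=C(CC1=O)O[C@H](c1cc(OC)c(OC)c(OC)c1)[C@H]2C | intermediate
22 | (2S,3S,5S)-5-allyl-6-(tert-butyldimethylsilyloxy)-5-methoxy-3-methyl-2-(3,4,5-trimethoxyphenyl)-2,3,4,5-tetrahydro-1-benzofuran | C=CC[C@]1(OC)CC2=C(C=C1O[Si](C)(C)C(C)(C)C)O[C@H](c1cc(OC)c(OC)c(OC)c1)[C@H]2C | intermediate
23 | (2S,3S,5S)-5-allyl-5-methoxy-3-methyl-2-(3,4,5-trimethoxyphenyl)-2,3-dihydro-1-benzofuran-6(5H)-one | C=CC[C@]1(OC)C=C2C(=CC1=O)O[C@H](c1cc(OC)c(OC)c(OC)c1)[C@H]2C | target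

Total step count: 13. Longest linear sequence: 12 (steps 1–3 and 5–13).

Steps most likely to fail

1. Step 11.
- What may go wrong: rhodium may enter the less hindered C3a–C4 bond, the tertiary alkyl–rhodium may lose a β-hydride, or C5 may ionise to an oxocarbenium ion and lose its configuration.
- Fallback, setting out from lactone 8 and returning at silyl dienol ether 22: ring A is built by carbonyl condensation and C5 is set by a chiral palladium catalyst. Commercial 3,3-dimethoxybutan-2-one loses methanol over TsOH on heating to give 3-methoxybut-3-en-2-one F1. Lactone 8 is silylated (LiN(i-Pr)2, Me3SiCl, THF, −78 °C) to its trimethylsilyl ketene acetal F2. F2 adds to F1 in a Mukaiyama–Michael reaction (Me3SiOTf cat., CH2Cl2, −78 °C), anti to the C3 methyl group, to give the keto lactone F3 as both C5 epimers. KOt-Bu in THF closes ring A by the classical 5-oxohexanoate-to-cyclohexane-1,3-dione acylation, which frees the C2 hydroxyl in the hydroxy diketone F4. TsOH in warm benzene re-closes ring B to the vinylogous ester F5. Kinetic deprotonation at C5 (LiN(SiMe3)2, THF, −78 °C) and allyl chloroformate give the allyl enol carbonate F6. Zerovalent palladium (Pd2(dba)3) with a t-Bu-PHOX ligand, its enantiomer chosen for 5S, then brings about decarboxylative asymmetric allylic alkylation to the conjugated ketone F7. Finally t-BuMe2SiOTf/Et3N removes the C3a hydrogen of F7 and gives 22, from which step 13 follows.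

2. Step 6.
- What may go wrong: Z geometry may be lost through rotation within the enolate ion pair or acid-induced rotation about the push–pull C3a=C5 bond. C-methylation may compete, and conversion may be sluggish because little enol is present.
- Fallback, setting out from keto lactone 13 and returning at ketone 21: C3a is erased in step 11, so only C5 counts, and the opposite alkene geometry can be paired with the opposite face. Methylation of the free, unchelated enolate (Cs2CO3, Me2SO4, DMF), in which the two oxygens turn away from each other, gives the E enol ether F8. i-Bu2AlH gives the E diol F9. Cyclopropanation as in step 8, but under the (4R,5R)-dioxaborolane, adds CH2 to the other face and gives the cyclopropane diol F10, the C3a epimer of 16 with C5 still S. TEMPO/PhI(OAc)2 gives the spiro lactone F11 and Cp2TiMe2 the vinylcyclopropane F12, in which the allyl group rather than the methoxy group faces C7a. Carbonylation as in step 11 flattens C3a and gives 21.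

3. Step 8.
- What may go wrong: facial selectivity may be poor because two zinc alkoxides compete for the boron controller. The 3-methoxyallylic alkoxide may be ionised by zinc diiodide, and excess carbenoid may slowly attack the allyl group.
- Fallback, setting out from enol ether lactone 14 and returning at spiro lactone 18, with no new compound: the lactone itself is cyclopropanated with a limiting amount of the more electrophilic carbenoid CF3CO2ZnCH2I (Et2Zn, CF3CO2H, CH2I2, CH2Cl2, 0 °C). Reagent control on an open chain is thereby replaced by substrate control, since the flat, rigid ring B leaves only the face anti to the C3 methyl open. Steps 7 and 9 then drop out. The price is the lower reactivity of the push–pull alkene relative to the allyl group.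

Further compounds
F1 | step 11 | 3-methoxybut-3-en-2-one | C=C(OC)C(C)=O
F2 | step 11 | {[(4S,5S)-4-methyl-5-(3,4,5-trimethoxyphenyl)-4,5-dihydrofuran-2-yl]oxy}trimethylsilane | C[Si](C)(C)OC1=C[C@H](C)[C@@H](c2cc(OC)c(OC)c(OC)c2)O1
F3 | step 11 | (3S,4S,5S)-3-(2-methoxy-3-oxobutyl)-4-methyl-5-(3,4,5-trimethoxyphenyl)dihydrofuran-2(3H)-one (epimers at the methoxy carbon) | CC(=O)C(OC)C[C@@H]1C(=O)O[C@H](c2cc(OC)c(OC)c(OC)c2)[C@H]1C
F4 | step 11 | 4-[(1S,2S)-1-hydroxy-1-(3,4,5-trimethoxyphenyl)propan-2-yl]-6-methoxycyclohexane-1,3-dione (epimers at the methoxy carbon) | COC1C[C@@H]([C@H](C)[C@H](O)c2cc(OC)c(OC)c(OC)c2)C(=O)CC1=O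
F5 | step 11 | (2S,3S,3aS)-5-methoxy-3-methyl-2-(3,4,5-trimethoxyphenyl)-3,3a,4,5-tetrahydro-1-benzofuran-6(2H)-one (C5 epimers) | COC1C[C@@H]2C(=CC1=O)O[C@H](c1cc(OC)c(OC)c(OC)c1)[C@H]2C
F6 | step 11 | allyl (2S,3S,3aS)-5-methoxy-3-methyl-2-(3,4,5-trimethoxyphenyl)-2,3,3a,4-tetrahydro-1-benzofuran-6-yl carbonate | C=CCOC(=O)OC1=C(OC)C[C@@H]2C(=C1)O[C@H](c1cc(OC)c(OC)c(OC)c1)[C@H]2C
F7 | step 11 | (2S,3S,3aS,5S)-5-allyl-5-methoxy-3-methyl-2-(3,4,5-trimethoxyphenyl)-3,3a,4,5-tetrahydro-1-benzofuran-6(2H)-one | C=CC[C@]1(OC)C[C@@H]2C(=CC1=O)O[C@H](c1cc(OC)c(OC)c(OC)c1)[C@H]2C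
F8 | step 6 | (3E,4S,5S)-3-(1-methoxybut-3-en-1-ylidene)-4-methyl-5-(3,4,5-trimethoxyphenyl)dihydrofuran-2(3H)-one | C=CC/C(OC)=C1\C(=O)O[C@H](c2cc(OC)c(OC)c(OC)c2)[C@H]1C
F9 | step 6 | (1S,2S,3E)-3-(hydroxymethyl)-4-methoxy-2-methyl-1-(3,4,5-trimethoxyphenyl)hepta-3,6-dien-1-ol | C=CC/C(OC)=C(\CO)[C@H](C)[C@H](O)c1cc(OC)c(OC)c(OC)c1
F10 | step 6 | {(1S,2S)-2-allyl-1-[(1S,2S)-1-hydroxy-1-(3,4,5-trimethoxyphenyl)propan-2-yl]-2-methoxycyclopropyl}methanol | C=CC[C@]1(OC)C[C@@]1(CO)[C@H](C)[C@H](O)c1cc(OC)c(OC)c(OC)c1
F11 | step 6 | (1S,3R,6S,7S)-1-allyl-1-methoxy-7-methyl-6-(3,4,5-trimethoxyphenyl)-5-oxaspiro[2.4]heptan-4-one | C=CC[C@]1(OC)C[C@]12C(=O)O[C@H](c1cc(OC)c(OC)c(OC)c1)[C@H]2C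
F12 | step 6 | (1S,3S,6S,7S)-1-allyl-1-methoxy-7-methyl-4-methylidene-6-(3,4,5-trimethoxyphenyl)-5-oxaspiro[2.4]heptane | C=CC[C@]1(OC)C[C@]12C(=C)O[C@H](c1cc(OC)c(OC)c(OC)c1)[C@H]2C
F0 | step 8 | none | none
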